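The target is (2S)-naringenin carrying an (R)-1-methylpiperidin-2-yl group (ring D) at C6 of ring A. The only stereocentre of ring D is C2'', the carbon bonded to both ring A and N1''. C3'' to C6'' are bare methylenes, so the distant C4''–C5'' bond is the natural place to open the ring. One ring-closing metathesis forms C4''=C5'' and the whole azacycle. Its precursor is a protonated acyclic amine: nitrogen bears methyl and allyl, and C2'', already fixed by sulfinimine allylation, bears allyl and a symmetrically protected phloroglucinol ring. Ring A is symmetric about its C6–C8a axis, so ring C is annulated without regiochemical choice, and one hydrogenation finishes.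

Key step: step 8

Remark: flavanone numbering is used (rings A, B, C; ring D is the piperidine, atoms doubly primed). The closed magnesium-chelate model is assumed to govern step 4 despite the two ortho benzyloxy groups, and this fixes the choice of the (S)-sulfinamide for an R centre at C2''.

Step 1
Reactants: 1 2,4,6-trihydroxybenzaldehyde
Product: 2 2,6-dihydroxy-4-(triisopropylsilyloxy)benzaldehyde
Conditions: TIPSCl (1.0 equiv), imidazole, DMF, 0 °C
Reagents that add atoms: triisopropylsilyl chloride, CC(C)[Si](Cl)(C(C)C)C(C)C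
Why: Chemoselective O-silylation: the C4 hydroxyl is the only one not hydrogen-bonded to the formyl oxygen and is the most acidic and least hindered, so one equivalent of the bulky chlorosilane should react there.

Step 2
Reactants: 2 2,6-dihydroxy-4-(triisopropylsilyloxy)benzaldehyde
Product: 3 2,6-bis(benzyloxy)-4-(triisopropylsilyloxy)benzaldehyde
Conditions: BnOH (2.4 equiv), PPh3, DIAD, THF, 0 °C to rt
Reagents that add atoms: benzyl alcohol, OCc1ccccc1
Why: Twofold Mitsunobu etherification alkylates the acidic, chelated ortho phenols under essentially neutral conditions, sparing the aryl silyl ether para to the formyl group that carbonate-mediated benzylation could strip.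

Step 3
Reactants: 3 2,6-bis(benzyloxy)-4-(triisopropylsilyloxy)benzaldehyde; 4 (S)-tert-butanesulfinamide
Product: 5 (S,E)-N-[2,6-bis(benzyloxy)-4-(triisopropylsilyloxy)benzylidene]-2-methylpropane-2-sulfinamide
Conditions: Ti(OEt)4 (3 equiv), THF, 65 °C
Reagents that add atoms: (S)-tert-butanesulfinamide (4), CC(C)(C)[S@](=O)N
Why: Sulfinimine formation by Ti(OEt)4-promoted condensation, in which the titanium alkoxide serves as Lewis acid and water scavenger and heating overcomes the hindered, electron-rich formyl group; only the E imine is expected.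

Step 4
Reactants: 5 (S,E)-sulfinimine; 6 allylmagnesium bromide
Product: 7 (S)-N-{(R)-1-[2,6-bis(benzyloxy)-4-(triisopropylsilyloxy)phenyl]but-3-en-1-yl}-2-methylpropane-2-sulfinamide
Conditions: allylMgBr (1 M in Et2O, 2 equiv), CH2Cl2, −78 °C; sat. aq NH4Cl
Reagents that add atoms: allylmagnesium bromide (6), C=CC[Mg]Br
Why: Diastereoselective 1,2-addition of an allyl Grignard reagent to a tert-butanesulfinimine in a non-coordinating solvent: in the closed six-membered chair with magnesium on the sulfinyl oxygen and tert-butyl equatorial, the (S)-sulfinyl group sends allyl to the Re face of C=N and sets C2'' as R, and any minor diastereomer is removed by chromatography.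

Step 5
Reactants: 7 (S,R)-homoallylic sulfinamide; 8 allyl bromide
Product: 9 (S)-N-allyl-N-{(R)-1-[2,6-bis(benzyloxy)-4-(triisopropylsilyloxy)phenyl]but-3-en-1-yl}-2-methylpropane-2-sulfinamide
Conditions: NaH (1.5 equiv), DMF, 0 °C; allyl bromide (2 equiv), 0 °C to rt
Reagents that add atoms: allyl bromide (8), C=CCBr
Why: SN2 N-alkylation of the sulfinamide anion, in which the sulfinyl group also acts as a protecting group limiting nitrogen to a single allylation, something a free primary amine would not guarantee.

Step 6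
Reactants: 9 N-allyl sulfinamide
Product: 10 (R)-N-allyl-1-[2,6-bis(benzyloxy)-4-(triisopropylsilyloxy)phenyl]but-3-en-1-amine
Conditions: HCl (4 M in dioxane, 2.5 equiv), MeOH, 0 °C, 30 min; cold 1 M aq NaOH
Reagents that add atoms: none
Why: Acid-catalysed methanolysis of the S–N bond (standard sulfinyl removal) is fast at 0 °C, so a short cold exposure should leave the aryl silyl ether, the benzyl ethers and the electron-rich benzylic C2''–N bond intact.

Step 7
Reactants: 10 secondary N-allyl amine
Product: 11 (R)-N-allyl-N-methyl-1-[2,6-bis(benzyloxy)-4-(triisopropylsilyloxy)phenyl]but-3-en-1-amine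
Conditions: 37% aq HCHO, NaBH(OAc)3, ClCH2CH2Cl, rt
Reagents that add atoms: formaldehyde, C=O
Why: Reductive amination with formaldehyde and NaBH(OAc)3 methylates the secondary amine once, cannot quaternise it, and touches neither alkene nor C2''.

Step 8
Reactants: 11 (R)-N-allyl-N-methyl homoallylic amine
Product: 14 (R)-2-[2,6-bis(benzyloxy)-4-(triisopropylsilyloxy)phenyl]-1-methyl-1,2,3,6-tetrahydropyridine, via diene ammonium tosylate 12 (not isolated), via tetrahydropyridinium tosylate 13 (not isolated)
Conditions: TsOH·H2O (1.05 equiv), CH2Cl2 (0.01 M), rt, 15 min; second-generation Grubbs catalyst RuCl2(=CHPh)(PCy3)(H2IMes) (5 mol %), 40 °C, Ar sparge; cold 1 M aq NaOH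
Reagents that add atoms: none
Why: Ring-closing olefin metathesis: loss of PCy3 from the precatalyst frees a 14-electron ruthenium benzylidene that takes up one terminal vinyl group of 12, and successive [2+2] cycloadditions and cycloreversions via ruthenacyclobutanes first load the carbene onto the substrate and then join C4'' to C5'', with ethylene escaping as gas and pulling the equilibrium forward. The closest known reaction type is the metathesis of N-allyl homoallylamine salts to 1,2,3,6-tetrahydropyridines. Ring D closes as an unstrained six-membered ring from a 1,7-diene by intramolecular carbene transfer between two monosubstituted alkenes, and the ring size enforces the cis C4''=C5'' geometry. No stereocentre is created, and C2'' (R, from step 4) lies two bonds from the nearest reacting carbon and is not touched. The selectivity needed is cyclisation in preference to oligomerisation, alkene migration and coordination of N1'' to ruthenium, and it is secured by high dilution, by the short tether and by complete protonation of N1'' by one equivalent of sulfonic acid. Nitrogen is deliberately kept as a basic N-methylamine, because a tris(alkoxy)benzylammonium ion resists heterolysis of the C2''–N bond far better than an N-acyl derivative would, here and in the acidic step 14, while the benzyl and silyl ethers are spectators.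

Step 9
Reactants: 14 silyl-protected tetrahydropyridine
Product: 15 3,5-bis(benzyloxy)-4-[(R)-1-methyl-1,2,3,6-tetrahydropyridin-2-yl]phenol
Conditions: Bu4NF (1.1 equiv), AcOH (1.1 equiv), THF, 0 °C
Reagents that add atoms: none
Why: Fluoride-induced desilylation driven by the strong Si–F bond; buffering with acetic acid keeps the liberated para-hydroxybenzylamine out of its phenoxide form and so away from quinone-methide-type loss of the amine, and 15 is used at once.

Step 10 (steps 10–12 run in parallel with steps 1–9)
Reactants: 16 4-hydroxybenzaldehyde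
Product: 17 benzyl 4-formylphenyl carbonate
Conditions: CbzCl (1.05 equiv), Et3N, CH2Cl2, 0 °C
Reagents that add atoms: benzyl chloroformate, O=C(Cl)OCc1ccccc1
Why: O-acylation of the phenol by a chloroformate gives an aryl benzyl carbonate, chosen because it makes the ring B oxygen a weak donor (suppressing ionisation at the future C2 in steps 13 and 14) and is still removed by hydrogenolysis in the last step.

Step 11
Reactants: 17 benzyl 4-formylphenyl carbonate; 18 tert-butyl diazoacetate
Product: 19 tert-butyl 3-{4-[(benzyloxycarbonyl)oxy]phenyl}-3-oxopropanoate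
Conditions: SnCl2 (10 mol %), CH2Cl2, rt
Reagents that add atoms: tert-butyl diazoacetate (18), CC(C)(C)OC(=O)C=[N+]=[N-]
Why: Roskamp reaction: SnCl2-catalysed addition of the diazoacetate to the aldehyde followed by a 1,2-hydride shift with loss of N2 gives the β-keto ester directly, under conditions too mild to harm the carbonate or the tert-butyl ester.

Step 12
Reactants: 19 β-keto ester
Product: 20 tert-butyl (3R)-3-{4-[(benzyloxycarbonyl)oxy]phenyl}-3-hydroxypropanoate
Conditions: RuCl[(R,R)-TsDPEN](p-cymene) (1 mol %), HCO2H/Et3N 5:2, EtOAc, 30 °C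
Reagents that add atoms: none
Why: Noyori–Ikariya asymmetric transfer hydrogenation of an aryl ketone: the (R,R)-TsDPEN ruthenium hydride delivers hydrogen to the face defined by the aryl/arene CH–π contact and should set the carbinol carbon as R, while the non-hydrogenolytic conditions leave the benzyl carbonate alone.

Step 13
Reactants: 15 phenol; 20 (3R)-β-hydroxy ester
Product: 21 tert-butyl (3S)-3-{4-[(benzyloxycarbonyl)oxy]phenyl}-3-{3,5-bis(benzyloxy)-4-[(R)-1-methyl-1,2,3,6-tetrahydropyridin-2-yl]phenoxy}propanoate
Conditions: PPh3 (1.5 equiv), DIAD (1.5 equiv, slow addition), toluene, 0 °C to rt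
Reagents that add atoms: none
Why: Mitsunobu etherification: the phenol displaces the oxyphosphonium-activated benzylic alcohol by SN2 with inversion, turning the R carbinol into the S-configured future C2, and the weakly donating carbonate on ring B together with a non-polar solvent and low temperature disfavours an SN1 leak.

Step 14
Reactants: 21 tert-butyl β-aryloxy ester
Product: 24 (2S)-5,7-bis(benzyloxy)-2-{4-[(benzyloxycarbonyl)oxy]phenyl}-6-[(R)-1-methyl-1,2,3,6-tetrahydropyridin-2-yl]chroman-4-one, via free carboxylic acid 22 (not isolated), via mixed trifluoroacetic anhydride 23 (not isolated)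
Conditions: TFA/CH2Cl2 1:2, 0 °C to rt; concentrate; (CF3CO)2O (3 equiv), CH2Cl2, 0 °C to rt; aq NaHCO3
Reagents that add atoms: none
Why: Acidolysis of the tert-butyl ester followed by intramolecular Friedel–Crafts acylation through the mixed anhydride closes six-membered ring C onto C4a; the two free positions of ring A are equivalent so only the 6-substituted chromanone can form, N1'' stays protonated and thus protected, and no base is present that could trigger retro-oxa-Michael loss of C2.

Step 15
Reactants: 24 protected flavanone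
Product: 25 (2S)-5,7-dihydroxy-2-(4-hydroxyphenyl)-6-[(2R)-1-methylpiperidin-2-yl]chroman-4-one (target)
Conditions: H2 (1 atm), Pd/C (10 wt %), AcOH (2 equiv), EtOAc–MeOH, rt; pH 7 phosphate buffer work-up
Reagents that add atoms: none
Why: Heterogeneous catalytic hydrogenation and hydrogenolysis: in one operation H2 on Pd/C saturates C4''=C5'' and cleaves both benzyl ethers and the benzyl carbonate (which then loses CO2), while acetic acid keeps N1'' protonated so that base-induced chalcone opening at C2 is avoided, and the hindered endocyclic C2''–N and C2–O1 benzylic bonds, which cleave more slowly, should survive at 1 atm and room temperature.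

Compound list
1 | 2,4,6-trihydroxybenzaldehyde | O=Cc1c(O)cc(O)cc1O | starting material
2 | 2,6-dihydroxy-4-(triisopropylsilyloxy)benzaldehyde | O=Cc1c(O)cc(O[Si](C(C)C)(C(C)C)C(C)C)cc1O | intermediate
3 | 2,6-bis(benzyloxy)-4-(triisopropylsilyloxy)benzaldehyde | O=Cc1c(OCc2ccccc2)cc(O[Si](C(C)C)(C(C)C)C(C)C)cc1OCc1ccccc1 | intermediate
4 | (S)-tert-butanesulfinamide ((S)-2-methylpropane-2-sulfinamide) | CC(C)(C)[S@](=O)N | starting material
5 | (S,E)-N-[2,6-bis(benzyloxy)-4-(triisopropylsilyloxy)benzylidene]-2-methylpropane-2-sulfinamide | CC(C)(C)[S@](=O)/N=C/c1c(OCc2ccccc2)cc(O[Si](C(C)C)(C(C)C)C(C)C)cc1OCc1ccccc1 | intermediate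
6 | allylmagnesium bromide | C=CC[Mg]Br | starting material
7 | (S)-N-{(R)-1-[2,6-bis(benzyloxy)-4-(triisopropylsilyloxy)phenyl]but-3-en-1-yl}-2-methylpropane-2-sulfinamide | C=CC[C@@H](N[S@@](=O)C(C)(C)C)c1c(OCc2ccccc2)cc(O[Si](C(C)C)(C(C)C)C(C)C)cc1OCc1ccccc1 | intermediate
8 | allyl bromide | C=CCBr | starting material
9 | (S)-N-allyl-N-{(R)-1-[2,6-bis(benzyloxy)-4-(triisopropylsilyloxy)phenyl]but-3-en-1-yl}-2-methylpropane-2-sulfinamide | C=CC[C@@H](N(CC=C)[S@@](=O)C(C)(C)C)c1c(OCc2ccccc2)cc(O[Si](C(C)C)(C(C)C)C(C)C)cc1OCc1ccccc1 | intermediate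
10 | (R)-N-allyl-1-[2,6-bis(benzyloxy)-4-(triisopropylsilyloxy)phenyl]but-3-en-1-amine | C=CC[C@@H](NCC=C)c1c(OCc2ccccc2)cc(O[Si](C(C)C)(C(C)C)C(C)C)cc1OCc1ccccc1 | intermediate
11 | (R)-N-allyl-N-methyl-1-[2,6-bis(benzyloxy)-4-(triisopropylsilyloxy)phenyl]but-3-en-1-amine | C=CC[C@@H](N(C)CC=C)c1c(OCc2ccccc2)cc(O[Si](C(C)C)(C(C)C)C(C)C)cc1OCc1ccccc1 | intermediate
12 | p-toluenesulfonate salt of 11 (N-protonated diene) | C=CC[C@@H]([NH+](C)CC=C)c1c(OCc2ccccc2)cc(O[Si](C(C)C)(C(C)C)C(C)C)cc1OCc1ccccc1.Cc1ccc(S(=O)(=O)[O-])cc1 | intermediate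
13 | p-toluenesulfonate salt of 14 (N-protonated tetrahydropyridine) | C[NH+]1CC=CC[C@@H]1c1c(OCc2ccccc2)cc(O[Si](C(C)C)(C(C)C)C(C)C)cc1OCc1ccccc1.Cc1ccc(S(=O)(=O)[O-])cc1 | intermediate
14 | (R)-2-[2,6-bis(benzyloxy)-4-(triisopropylsilyloxy)phenyl]-1-methyl-1,2,3,6-tetrahydropyridine | CN1CC=CC[C@@H]1c1c(OCc2ccccc2)cc(O[Si](C(C)C)(C(C)C)C(C)C)cc1OCc1ccccc1 | intermediate
15 | 3,5-bis(benzyloxy)-4-[(R)-1-methyl-1,2,3,6-tetrahydropyridin-2-yl]phenol | CN1CC=CC[C@@H]1c1c(OCc2ccccc2)cc(O)cc1OCc1ccccc1 | intermediate
16 | 4-hydroxybenzaldehyde | O=Cc1ccc(O)cc1 | starting material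
17 | benzyl 4-formylphenyl carbonate | O=Cc1ccc(OC(=O)OCc2ccccc2)cc1 | intermediate
18 | tert-butyl diazoacetate | CC(C)(C)OC(=O)C=[N+]=[N-] | starting material
19 | tert-butyl 3-{4-[(benzyloxycarbonyl)oxy]phenyl}-3-oxopropanoate | CC(C)(C)OC(=O)CC(=O)c1ccc(OC(=O)OCc2ccccc2)cc1 | intermediate
20 | tert-butyl (3R)-3-{4-[(benzyloxycarbonyl)oxy]phenyl}-3-hydroxypropanoate | CC(C)(C)OC(=O)C[C@@H](O)c1ccc(OC(=O)OCc2ccccc2)cc1 | intermediate
21 | tert-butyl (3S)-3-{4-[(benzyloxycarbonyl)oxy]phenyl}-3-{3,5-bis(benzyloxy)-4-[(R)-1-methyl-1,2,3,6-tetrahydropyridin-2-yl]phenoxy}propanoate | CN1CC=CC[C@@H]1c1c(OCc2ccccc2)cc(O[C@@H](CC(=O)OC(C)(C)C)c2ccc(OC(=O)OCc3ccccc3)cc2)cc1OCc1ccccc1 | intermediate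
22 | (3S)-carboxylic acid from 21 (present as its trifluoroacetate salt, drawn neutral) | CN1CC=CC[C@@H]1c1c(OCc2ccccc2)cc(O[C@@H](CC(=O)O)c2ccc(OC(=O)OCc3ccccc3)cc2)cc1OCc1ccccc1 | intermediate
23 | mixed anhydride of 22 and trifluoroacetic acid (drawn neutral) | CN1CC=CC[C@@H]1c1c(OCc2ccccc2)cc(O[C@@H](CC(=O)OC(=O)C(F)(F)F)c2ccc(OC(=O)OCc3ccccc3)cc2)cc1OCc1ccccc1 | intermediate
24 | (2S)-5,7-bis(benzyloxy)-2-{4-[(benzyloxycarbonyl)oxy]phenyl}-6-[(R)-1-methyl-1,2,3,6-tetrahydropyridin-2-yl]chroman-4-one | CN1CC=CC[C@@H]1c1c(OCc2ccccc2)cc2c(c1OCc1ccccc1)C(=O)C[C@@H](c1ccc(OC(=O)OCc3ccccc3)cc1)O2 | intermediate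
25 | (2S)-5,7-dihydroxy-2-(4-hydroxyphenyl)-6-[(2R)-1-methylpiperidin-2-yl]chroman-4-one | CN1CCCC[C@@H]1c1c(O)cc2c(c1O)C(=O)C[C@@H](c1ccc(O)cc1)O2 | target

Total steps: 15. Longest linear sequence: 12 steps (steps 1–9 and 13–15); steps 10–12 form the parallel branch.

Steps most likely to fail

Step 13 (Mitsunobu etherification).
- What may go wrong: the activated β-hydroxy ester may undergo β-elimination towards the cinnamate. Partial ionisation of the benzylic oxyphosphonium may also erode the configuration at the future C2.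
- Fallback idea: ring C is closed by a reversible oxa-Michael addition instead, and the resident C2'' centre is used to separate the C2 epimers. The fallback sets out from 15 and comes back at 25.
- Route: Friedel–Crafts C-acetylation of 15 with AcOH/(CF3CO)2O, followed by brief methanolysis of any aryl ester, should give the 2-hydroxyacetophenone F1. Claisen–Schmidt condensation with 4-(benzyloxy)benzaldehyde (KOH, EtOH, rt) should give the 2'-hydroxychalcone F2.
- NaOAc in refluxing EtOH then closes ring C to the (2S)-flavanone F3 and the (2R)-flavanone F4. These are diastereomers and are parted by chromatography or salt crystallisation, and F4 is re-equilibrated under the same conditions. Hydrogenation of F3 as in step 15 gives 25.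

Step 8 (ring-closing metathesis of the ammonium salt).
- What may go wrong: traces of unprotonated amine may deactivate ruthenium, ruthenium hydrides may shift the alkenes, and the warm salt may slowly lose its amine by heterolysis at C2''.
- Fallback idea: the same C4''=C5'' bond is closed while nitrogen is still a non-basic sulfinamide, and the methyl group is added afterwards. The fallback sets out from 9 and comes back at 14.
- Route: treatment of 9 with RuCl2(=CHPh)(PCy3)(H2IMes) in CH2Cl2 at 40 °C, with no acid, should give the N-sulfinyl tetrahydropyridine F5. HCl/MeOH at 0 °C frees the secondary tetrahydropyridine F6, and reductive methylation (aq HCHO, NaBH(OAc)3) delivers 14.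

Step 15 (global hydrogenation).
- What may go wrong: the benzylic C2''–N or C2–O1 bonds may undergo hydrogenolysis, debenzylation may stall through amine poisoning of palladium, and C2 may epimerise during a long reaction.
- Fallback idea: the two tasks are separated and metal-catalysed hydrogenolysis is avoided. The fallback sets out from 24 and comes back at 25.
- Route: diimide, generated from 2-nitrobenzenesulfonyl hydrazide and Et3N in CH2Cl2 at rt, saturates only C4''=C5'' to give the protected piperidinyl flavanone F7. BCl3 with pentamethylbenzene as benzyl-cation scavenger (CH2Cl2, −78 °C) then removes the two benzyl ethers and the benzyl carbonate to give 25.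

Further compounds
F1 | step 13 | 1-{2,4-bis(benzyloxy)-6-hydroxy-3-[(R)-1-methyl-1,2,3,6-tetrahydropyridin-2-yl]phenyl}ethan-1-one | CN1CC=CC[C@@H]1c1c(OCc2ccccc2)cc(O)c(C(C)=O)c1OCc1ccccc1
F2 | step 13 | (E)-1-{2,4-bis(benzyloxy)-6-hydroxy-3-[(R)-1-methyl-1,2,3,6-tetrahydropyridin-2-yl]phenyl}-3-[4-(benzyloxy)phenyl]prop-2-en-1-one | CN1CC=CC[C@@H]1c1c(OCc2ccccc2)cc(O)c(C(=O)/C=C/c2ccc(OCc3ccccc3)cc2)c1OCc1ccccc1
F3 | step 13 | (2S)-5,7-bis(benzyloxy)-2-[4-(benzyloxy)phenyl]-6-[(R)-1-methyl-1,2,3,6-tetrahydropyridin-2-yl]chroman-4-one | CN1CC=CC[C@@H]1c1c(OCc2ccccc2)cc2c(c1OCc1ccccc1)C(=O)C[C@@H](c1ccc(OCc3ccccc3)cc1)O2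
F4 | step 13 | (2R)-5,7-bis(benzyloxy)-2-[4-(benzyloxy)phenyl]-6-[(R)-1-methyl-1,2,3,6-tetrahydropyridin-2-yl]chroman-4-one | CN1CC=CC[C@@H]1c1c(OCc2ccccc2)cc2c(c1OCc1ccccc1)C(=O)C[C@H](c1ccc(OCc3ccccc3)cc1)O2
F5 | step 8 | (R)-2-[2,6-bis(benzyloxy)-4-(triisopropylsilyloxy)phenyl]-1-[(S)-tert-butylsulfinyl]-1,2,3,6-tetrahydropyridine | CC(C)(C)[S@](=O)N1CC=CC[C@@H]1c1c(OCc2ccccc2)cc(O[Si](C(C)C)(C(C)C)C(C)C)cc1OCc1ccccc1
F6 | step 8 | (R)-2-[2,6-bis(benzyloxy)-4-(triisopropylsilyloxy)phenyl]-1,2,3,6-tetrahydropyridine | N1CC=CC[C@@H]1c1c(OCc2ccccc2)cc(O[Si](C(C)C)(C(C)C)C(C)C)cc1OCc1ccccc1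
F7 | step 15 | (2S)-5,7-bis(benzyloxy)-2-{4-[(benzyloxycarbonyl)oxy]phenyl}-6-[(2R)-1-methylpiperidin-2-yl]chroman-4-one | CN1CCCC[C@@H]1c1c(OCc2ccccc2)cc2c(c1OCc1ccccc1)C(=O)C[C@@H](c1ccc(OC(=O)OCc3ccccc3)cc1)O2
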